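Numbering (halimane): ring A = C1–C5 + C10, ring B = C5–C10, side chain C11–C15 with C16 on C13, C17 on C8, C18/C19 on C4, C20 on C9, glycerol C1'–C3'.
Retrosynthetic cuts, in order: the C3' acetate and the masked C2',C3' diol; C12–C13 (decalin joined to glyceryl ester); C9–C11, with C1=C10 moved back to C9=C10 (Claisen); C1–C10 (ring A); C9–C20; C3–C4. This leaves (R)-pulegone, which supplies all of ring B plus C4 and C17–C19.
Enabling feature: C13 is a CH(CH3) β to the ester carbonyl C15, so C13=C14–C15(=O)O–C1' is a latent (E)-crotonate. C12 is an unbranched primary CH2 kept one carbon (C11) away from quaternary C9 of ring B, so it can be a stable Grignard carbon. One ligand-controlled 1,4-addition therefore makes C12–C13, sets C13 and brings in the whole chiral glycerol ester.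
Forward order: ring B (pulegone), C1–C3 arm on C4, C20, ring A by C1–C10 closure, [3,3] shift that builds C9 and places C1=C10, C12 bromide, chain union, glycerol unmasking, C3' acetylation.
Stereochemistry: C8 from pulegone; C5 by equilibration (trans to C17); a temporary C1 carbinol by allylic 1,3-strain in the ring A chair; C9 by suprafacial transfer from C1; C13 from the copper ligand; C2' from (R)-solketal.

Key step: step 10

Assumption: the (S,R)-configured ferrocenyl diphosphine is taken to direct the copper-bound alkyl group to the Si face of C13 of an (E)-crotonate. Its mirror image is equally available and would replace it, with nothing else changed, should a model addition show the opposite sense.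

Step 1
Reactants: 1 (R)-(+)-pulegone; 2 2-(2-bromoethyl)-1,3-dioxolane
Product: 5 (2S,5R)-2-[4-(1,3-dioxolan-2-yl)-2-methylbutan-2-yl]-5-methylcyclohexan-1-one, via Grignard reagent 3 (not isolated), via bromomagnesium enolate 4 (not isolated)
Conditions: Mg, THF, 25 °C (2 to 3); CuBr·SMe2 (10 mol %), 1, THF–Me2S, −40 to 0 °C; H2O; crude, KOH, EtOH–H2O, reflux
Reagents that add atoms: none
Why: Copper-catalysed 1,4-addition of a Grignard reagent to the s-cis exocyclic enone of pulegone (the reaction type by which 8-substituted menthones are made) forms C3–C4 and quaternary C4, and base equilibration of the enolisable C5 should favour the menthone-like trans isomer, in which the bulky C5 substituent and C17 are both equatorial (5S).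

Step 2
Reactants: 5 (2S,5R)-2-[4-(1,3-dioxolan-2-yl)-2-methylbutan-2-yl]-5-methylcyclohexan-1-one
Product: 7 (2S,3R,6S)-6-[4-(1,3-dioxolan-2-yl)-2-methylbutan-2-yl]-2,3-dimethylcyclohexan-1-one, via lithium enolate 6 (not isolated)
Conditions: LiN(i-Pr)2, THF, −78 °C; MeI, −78 to −20 °C
Reagents that add atoms: iodomethane, CI
Why: Kinetic enolate alkylation, in which LiN(i-Pr)2 should take a proton from the open C9 methylene and not the C5–H shielded by quaternary C4, MeI then brings in C20, and the configuration at C9 (equatorial methyl expected) does not matter because C9 becomes trigonal in step 3.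

Step 3
Reactants: 7 (2S,3R,6S)-6-[4-(1,3-dioxolan-2-yl)-2-methylbutan-2-yl]-2,3-dimethylcyclohexan-1-one
Product: 9 (3R,6S)-6-[4-(1,3-dioxolan-2-yl)-2-methylbutan-2-yl]-2,3-dimethylcyclohex-1-en-1-yl trifluoromethanesulfonate, via potassium enolate 8 (not isolated)
Conditions: KN(SiMe3)2, THF, −78 to 0 °C; N-(5-chloropyridin-2-yl)bis(trifluoromethanesulfonimide), −78 to 25 °C
Reagents that add atoms: N-(5-chloropyridin-2-yl)bis(trifluoromethanesulfonimide), FC(F)(F)S(=O)(=O)N(c1ccc(Cl)cn1)S(=O)(=O)C(F)(F)F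
Why: O-Sulfonylation of a ketone enolate, in which enolisation toward C9 should prevail because the alternative C5=C10 enolate would carry the tert-alkyl group on a tetrasubstituted double bond and its proton is shielded by C4, so the C9=C10 alkenyl triflate should result with C5 and C8 untouched.

Step 4
Reactants: 9 (3R,6S)-6-[4-(1,3-dioxolan-2-yl)-2-methylbutan-2-yl]-2,3-dimethylcyclohex-1-en-1-yl trifluoromethanesulfonate
Product: 10 (3R,6S)-2,3-dimethyl-6-(2-methyl-5-oxopentan-2-yl)cyclohex-1-en-1-yl trifluoromethanesulfonate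
Conditions: 1 M HCl, THF, 25 °C
Reagents that add atoms: water, O
Why: Acid-catalysed acetal hydrolysis, to which the electron-poor alkenyl triflate is inert, frees the C1 aldehyde, and C5 is no longer enolisable.

Step 5
Reactants: 10 (3R,6S)-2,3-dimethyl-6-(2-methyl-5-oxopentan-2-yl)cyclohex-1-en-1-yl trifluoromethanesulfonate
Product: 12 (1S,4aS,7R)-4,4,7,8-tetramethyl-1,2,3,4,4a,5,6,7-octahydronaphthalen-1-ol, via alkenylchromium dichloride 11 (not isolated)
Conditions: CrCl2 (4 equiv), NiCl2 (2 mol %), DMF, 25 °C, 0.01 M; H2O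
Reagents that add atoms: none
Why: Intramolecular Nozaki–Hiyama–Kishi reaction, in which zerovalent nickel inserts into the C10–OTf bond, transmetalation gives the trivalent alkenylchromium 11, and its 6-exo addition to the C1 aldehyde (helped by the gem-dimethyl group at C4) closes ring A, the C1 oxygen being expected axial on the α face (1S) because the ring A chair is fixed by C5 and an equatorial C1–O bond would be eclipsed with C20 across C9=C10 (allylic 1,3-strain).

Step 6
Reactants: 12 (1S,4aS,7R)-4,4,7,8-tetramethyl-1,2,3,4,4a,5,6,7-octahydronaphthalen-1-ol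
Product: 14 N,N-dimethyl-2-[(1R,2R,4aS)-1,2,5,5-tetramethyl-1,2,3,4,4a,5,6,7-octahydronaphthalen-1-yl]acetamide, via ketene N,O-acetal 13 (not isolated)
Conditions: MeC(OMe)2NMe2 (5 equiv), xylene, 140 °C, MeOH distilled off
Reagents that add atoms: 1,1-dimethoxy-N,N-dimethylethan-1-amine, COC(C)(OC)N(C)C
Why: Eschenmoser–Claisen rearrangement, in which alcohol exchange and loss of methanol give the ketene N,O-acetal 13, whose suprafacial [3,3] shift passes the chirality of the axial C1–O bond to the α face of C9, so that C9–C11 and the quaternary centre (9R, C11 cis to C17) form while the double bond moves regiospecifically to C1=C10 and the helper oxygen leaves C1.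

Step 7
Reactants: 14 N,N-dimethyl-2-[(1R,2R,4aS)-1,2,5,5-tetramethyl-1,2,3,4,4a,5,6,7-octahydronaphthalen-1-yl]acetamide
Product: 15 2-[(1R,2R,4aS)-1,2,5,5-tetramethyl-1,2,3,4,4a,5,6,7-octahydronaphthalen-1-yl]ethan-1-ol
Conditions: LiEt3BH (3 equiv), THF, 0 to 25 °C; H2O
Reagents that add atoms: none
Why: Reduction of a tertiary amide with LiEt3BH proceeds with C–N cleavage to the primary alcohol and should leave the hindered trisubstituted alkene alone.

Step 8
Reactants: 15 2-[(1R,2R,4aS)-1,2,5,5-tetramethyl-1,2,3,4,4a,5,6,7-octahydronaphthalen-1-yl]ethan-1-ol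
Product: 16 (1R,2R,4aS)-1-(2-bromoethyl)-1,2,5,5-tetramethyl-1,2,3,4,4a,5,6,7-octahydronaphthalene
Conditions: CBr4, PPh3, CH2Cl2, 0 °C
Reagents that add atoms: tetrabromomethane, BrC(Br)(Br)Br
Why: Appel reaction, a neutral SN2 displacement of the oxyphosphonium ion at primary C12 that avoids acid, which might shift the C1=C10 double bond.

Step 9
Reactants: 17 (R)-solketal, [(4R)-2,2-dimethyl-1,3-dioxolan-4-yl]methanol; 18 (E)-crotonic anhydride
Product: 19 [(4S)-2,2-dimethyl-1,3-dioxolan-4-yl]methyl (E)-but-2-enoate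
Conditions: pyridine (2 equiv), 4-(dimethylamino)pyridine (5 mol %), CH2Cl2, 0 to 25 °C
Reagents that add atoms: none
Why: 4-(Dimethylamino)pyridine-catalysed acylation of the primary alcohol with the anhydride (chosen over the acid chloride to avoid deconjugation through a vinylketene) should keep the (E)-geometry, and the C2' stereocentre is not touched.

Step 10
Reactants: 16 (1R,2R,4aS)-1-(2-bromoethyl)-1,2,5,5-tetramethyl-1,2,3,4,4a,5,6,7-octahydronaphthalene; 19 [(4S)-2,2-dimethyl-1,3-dioxolan-4-yl]methyl (E)-but-2-enoate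
Product: 22 [(4S)-2,2-dimethyl-1,3-dioxolan-4-yl]methyl (3R)-3-methyl-5-[(1R,2R,4aS)-1,2,5,5-tetramethyl-1,2,3,4,4a,5,6,7-octahydronaphthalen-1-yl]pentanoate, via Grignard reagent 20 (not isolated), via bromomagnesium ester enolate 21 (not isolated)
Conditions: Mg, Et2O, reflux (16 to 20); CuBr·SMe2 (5 mol %), (S)-1-[(R)-2-(diphenylphosphino)ferrocenyl]ethyldicyclohexylphosphine (6 mol %), t-BuOMe, −75 °C, 19 added slowly; H2O
Reagents that add atoms: none
Why: Grignard reagent 20 and the CuBr–diphosphine complex form a chiral alkylcopper–magnesium species of monovalent copper that binds the C13=C14 bond of 19, adds oxidatively at C13 to a trivalent copper σ-alkyl and reductively eliminates to make C12–C13, leaving enolate 21, which is protonated on quench. The closest known reaction type is the copper/ferrocenyl-diphosphine-catalysed enantioselective conjugate addition of linear primary alkylmagnesium bromides to (E)-crotonates and other β-alkyl acrylic esters in t-BuOMe at −75 °C. No ring is closed. The only new stereocentre, C13, is controlled by the ligand, which should present the Si face of C13 to the copper-bound C12 and so give 13R, while C9 on the nucleophile and C2' on the acceptor lie outside the copper coordination sphere and should not override it. The step needs 1,4- over 1,2-selectivity and clean face selectivity; these are secured by the ligand-accelerated copper pathway at −75 °C, the single (E)-geometry of 19, the low carbonyl reactivity of an alkyl ester, the C11 spacer that keeps C12 unbranched, and the fact that C12 cannot close onto C1=C10 without making a cyclobutane, and the acetonide and the trisubstituted alkene are inert. In one operation the step completes the C20 acyl skeleton, sets the remote stereocentre and attaches the glycerol with its own stereocentre.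

Step 11
Reactants: 22 [(4S)-2,2-dimethyl-1,3-dioxolan-4-yl]methyl (3R)-3-methyl-5-[(1R,2R,4aS)-1,2,5,5-tetramethyl-1,2,3,4,4a,5,6,7-octahydronaphthalen-1-yl]pentanoate
Product: 23 (2S)-2,3-dihydroxypropyl (3R)-3-methyl-5-[(1R,2R,4aS)-1,2,5,5-tetramethyl-1,2,3,4,4a,5,6,7-octahydronaphthalen-1-yl]pentanoate
Conditions: AcOH–H2O (4:1), 40 °C
Reagents that add atoms: none
Why: Mild acid hydrolysis of the terminal acetonide should free the C2',C3' diol without acyl migration or isomerisation of C1=C10.

Step 12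
Reactants: 23 (2S)-2,3-dihydroxypropyl (3R)-3-methyl-5-[(1R,2R,4aS)-1,2,5,5-tetramethyl-1,2,3,4,4a,5,6,7-octahydronaphthalen-1-yl]pentanoate
Product: 24 (2S)-3-acetoxy-2-hydroxypropyl (3R)-3-methyl-5-[(1R,2R,4aS)-1,2,5,5-tetramethyl-1,2,3,4,4a,5,6,7-octahydronaphthalen-1-yl]pentanoate (target)
Conditions: AcCl (1.05 equiv), 2,4,6-collidine, CH2Cl2, −78 °C
Reagents that add atoms: acetyl chloride, CC(=O)Cl
Why: Selective acylation of a primary over a secondary alcohol with AcCl and the hindered base 2,4,6-collidine at low temperature should acetylate only C3'–OH and leave no time for a 1,2-acyl shift.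

Compound list
1 | (R)-(+)-pulegone | C[C@@H]1CCC(=C(C)C)C(=O)C1 | starting material
2 | 2-(2-bromoethyl)-1,3-dioxolane | BrCCC1OCCO1 | starting material
3 | [2-(1,3-dioxolan-2-yl)ethyl]magnesium bromide | Br[Mg]CCC1OCCO1 | intermediate
4 | bromomagnesium (5R)-2-[4-(1,3-dioxolan-2-yl)-2-methylbutan-2-yl]-5-methylcyclohex-1-en-1-olate | C[C@@H]1CCC(C(C)(C)CCC2OCCO2)=C(O[Mg]Br)C1 | intermediate
5 | (2S,5R)-2-[4-(1,3-dioxolan-2-yl)-2-methylbutan-2-yl]-5-methylcyclohexan-1-one | C[C@@H]1CC[C@@H](C(C)(C)CCC2OCCO2)C(=O)C1 | intermediate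
6 | lithium (3R,6S)-6-[4-(1,3-dioxolan-2-yl)-2-methylbutan-2-yl]-3-methylcyclohex-1-en-1-olate | C[C@@H]1CC[C@@H](C(C)(C)CCC2OCCO2)C(O[Li])=C1 | intermediate
7 | (2S,3R,6S)-6-[4-(1,3-dioxolan-2-yl)-2-methylbutan-2-yl]-2,3-dimethylcyclohexan-1-one | C[C@@H]1CC[C@@H](C(C)(C)CCC2OCCO2)C(=O)[C@H]1C | intermediate
8 | potassium (3R,6S)-6-[4-(1,3-dioxolan-2-yl)-2-methylbutan-2-yl]-2,3-dimethylcyclohex-1-en-1-olate | C[C@@H]1CC[C@@H](C(C)(C)CCC2OCCO2)C(O[K])=C1C | intermediate
9 | (3R,6S)-6-[4-(1,3-dioxolan-2-yl)-2-methylbutan-2-yl]-2,3-dimethylcyclohex-1-en-1-yl trifluoromethanesulfonate | C[C@@H]1CC[C@@H](C(C)(C)CCC2OCCO2)C(OS(=O)(=O)C(F)(F)F)=C1C | intermediate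
10 | (3R,6S)-2,3-dimethyl-6-(2-methyl-5-oxopentan-2-yl)cyclohex-1-en-1-yl trifluoromethanesulfonate | C[C@@H]1CC[C@@H](C(C)(C)CCC=O)C(OS(=O)(=O)C(F)(F)F)=C1C | intermediate
11 | dichloro[(3R,6S)-2,3-dimethyl-6-(2-methyl-5-oxopentan-2-yl)cyclohex-1-en-1-yl]chromium | C[C@@H]1CC[C@@H](C(C)(C)CCC=O)C([Cr](Cl)Cl)=C1C | intermediate
12 | (1S,4aS,7R)-4,4,7,8-tetramethyl-1,2,3,4,4a,5,6,7-octahydronaphthalen-1-ol (1α-hydroxy, C9=C10) | C[C@@H]1CC[C@H]2C(C)(C)CC[C@H](O)C2=C1C | intermediate
13 | (1S,4aS,7R)-1-{[1-(dimethylamino)ethenyl]oxy}-4,4,7,8-tetramethyl-1,2,3,4,4a,5,6,7-octahydronaphthalene | C[C@@H]1CC[C@H]2C(C)(C)CC[C@H](OC(=C)N(C)C)C2=C1C | intermediate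
14 | N,N-dimethyl-2-[(1R,2R,4aS)-1,2,5,5-tetramethyl-1,2,3,4,4a,5,6,7-octahydronaphthalen-1-yl]acetamide | CN(C)C(=O)C[C@@]1(C)C2=CCCC(C)(C)[C@@H]2CC[C@H]1C | intermediate
15 | 2-[(1R,2R,4aS)-1,2,5,5-tetramethyl-1,2,3,4,4a,5,6,7-octahydronaphthalen-1-yl]ethan-1-ol | OCC[C@@]1(C)C2=CCCC(C)(C)[C@@H]2CC[C@H]1C | intermediate
16 | (1R,2R,4aS)-1-(2-bromoethyl)-1,2,5,5-tetramethyl-1,2,3,4,4a,5,6,7-octahydronaphthalene | BrCC[C@@]1(C)C2=CCCC(C)(C)[C@@H]2CC[C@H]1C | intermediate
17 | (R)-solketal, [(4R)-2,2-dimethyl-1,3-dioxolan-4-yl]methanol | CC1(C)OC[C@@H](CO)O1 | starting material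
18 | (E)-crotonic anhydride | C/C=C/C(=O)OC(=O)/C=C/C | starting material
19 | [(4S)-2,2-dimethyl-1,3-dioxolan-4-yl]methyl (E)-but-2-enoate | C/C=C/C(=O)OC[C@@H]1COC(C)(C)O1 | intermediate
20 | {2-[(1R,2R,4aS)-1,2,5,5-tetramethyl-1,2,3,4,4a,5,6,7-octahydronaphthalen-1-yl]ethyl}magnesium bromide | Br[Mg]CC[C@@]1(C)C2=CCCC(C)(C)[C@@H]2CC[C@H]1C | intermediate
21 | bromomagnesium enolate of 22 (C14=C15, enolate geometry not defined) | CC1(C)OC[C@@H](COC(O[Mg]Br)=C[C@H](C)CC[C@@]2(C)C3=CCCC(C)(C)[C@@H]3CC[C@H]2C)O1 | intermediate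
22 | [(4S)-2,2-dimethyl-1,3-dioxolan-4-yl]methyl (3R)-3-methyl-5-[(1R,2R,4aS)-1,2,5,5-tetramethyl-1,2,3,4,4a,5,6,7-octahydronaphthalen-1-yl]pentanoate | CC1(C)OC[C@@H](COC(=O)C[C@H](C)CC[C@@]2(C)C3=CCCC(C)(C)[C@@H]3CC[C@H]2C)O1 | intermediate
23 | (2S)-2,3-dihydroxypropyl (3R)-3-methyl-5-[(1R,2R,4aS)-1,2,5,5-tetramethyl-1,2,3,4,4a,5,6,7-octahydronaphthalen-1-yl]pentanoate | OC[C@H](O)COC(=O)C[C@H](C)CC[C@@]1(C)C2=CCCC(C)(C)[C@@H]2CC[C@H]1C | intermediate
24 | (2S)-3-acetoxy-2-hydroxypropyl (3R)-3-methyl-5-[(1R,2R,4aS)-1,2,5,5-tetramethyl-1,2,3,4,4a,5,6,7-octahydronaphthalen-1-yl]pentanoate | CC(=O)OC[C@H](O)COC(=O)C[C@H](C)CC[C@@]1(C)C2=CCCC(C)(C)[C@@H]2CC[C@H]1C | target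

Total step count: 12. Longest linear sequence: 11 (steps 1–8 and 10–12).

Steps most likely to fail

Step 10. Enantioface control may erode through a ligand-free background addition (magnesium chelated by the ester and dioxolane oxygens). The ester may also suffer competing 1,2-attack, or magnesium insertion may stay incomplete on small scale. The fallback replaces catalyst control by a stereospecific substitution.
- It sets out from 16, which is turned into Grignard reagent 20 as before.
- With CuBr·SMe2 (10 mol %) in THF–Me2S at −30 °C, 20 should open commercial (R)-4-methyloxetan-2-one at its alkyl C–O bond. C12 attacks C13 by SN2 with inversion, and the strain of the four-membered lactone drives the substitution.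
- Work-up with 1 M HCl should give (3R)-3-methyl-5-[(1R,2R,4aS)-1,2,5,5-tetramethyl-1,2,3,4,4a,5,6,7-octahydronaphthalen-1-yl]pentanoic acid F1.
- Carbodiimide esterification of F1 with 17 (N-(3-dimethylaminopropyl)-N'-ethylcarbodiimide hydrochloride, 4-(dimethylamino)pyridine, CH2Cl2) comes back to the route at 22.

Step 6. The [3,3] shift onto the fully substituted C9 may be slow at the temperature at which the allylic C1 oxygen function is lost by elimination. The fallback uses a low-temperature [2,3] shift followed by a one-carbon extension.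
- It sets out from 12, which with KH and ICH2SnBu3 in THF should give the tributylstannylmethyl ether F2.
- n-BuLi in THF at −78 °C triggers tin–lithium exchange and a suprafacial Wittig–Still rearrangement. This delivers C11 to the α face of C9 and places C1=C10, giving [(1R,2R,4aS)-1,2,5,5-tetramethyl-1,2,3,4,4a,5,6,7-octahydronaphthalen-1-yl]methanol F3.
- Dess–Martin oxidation gives the C11 carbaldehyde F4.
- Wittig methylenation with Ph3P=CH2 gives the C9-vinyl compound F5.
- 9-Borabicyclo[3.3.1]nonane should add only to the monosubstituted C11=C12 bond, giving the B-alkylborane F6.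
- NaOH/H2O2 oxidation comes back to the route at 15.

Step 5. The addition of the alkenylchromium to the aldehyde may show poor facial selectivity at C1, which would be passed on to C9 in step 6. The fallback replaces substrate control by reagent control.
- It sets out from 12 as obtained from the cyclisation, whatever its composition at C1.
- Dess–Martin oxidation gives (4aS,7R)-4,4,7,8-tetramethyl-3,4,4a,5,6,7-hexahydronaphthalen-1(2H)-one F7.
- Corey–Bakshi–Shibata reduction with (R)-1-methyl-3,3-diphenyltetrahydro-1H,3H-pyrrolo[1,2-c][1,3,2]oxazaborole (10 mol %) and BH3·SMe2 treats the alkylidene side as the large group. It should come back to the route at 12 with the 1S carbinol.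

Further compounds
F1 | step 10 | (3R)-3-methyl-5-[(1R,2R,4aS)-1,2,5,5-tetramethyl-1,2,3,4,4a,5,6,7-octahydronaphthalen-1-yl]pentanoic acid | OC(=O)C[C@H](C)CC[C@@]1(C)C2=CCCC(C)(C)[C@@H]2CC[C@H]1C
F2 | step 6 | tributyl({[(1S,4aS,7R)-4,4,7,8-tetramethyl-1,2,3,4,4a,5,6,7-octahydronaphthalen-1-yl]oxy}methyl)stannane | C[C@@H]1CC[C@H]2C(C)(C)CC[C@H](OC[Sn](CCCC)(CCCC)CCCC)C2=C1C
F3 | step 6 | [(1R,2R,4aS)-1,2,5,5-tetramethyl-1,2,3,4,4a,5,6,7-octahydronaphthalen-1-yl]methanol | OC[C@@]1(C)C2=CCCC(C)(C)[C@@H]2CC[C@H]1C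
F4 | step 6 | (1R,2R,4aS)-1,2,5,5-tetramethyl-1,2,3,4,4a,5,6,7-octahydronaphthalene-1-carbaldehyde | O=C[C@@]1(C)C2=CCCC(C)(C)[C@@H]2CC[C@H]1C
F5 | step 6 | (1R,2R,4aS)-1-ethenyl-1,2,5,5-tetramethyl-1,2,3,4,4a,5,6,7-octahydronaphthalene | C=C[C@@]1(C)C2=CCCC(C)(C)[C@@H]2CC[C@H]1C
F6 | step 6 | 9-{2-[(1R,2R,4aS)-1,2,5,5-tetramethyl-1,2,3,4,4a,5,6,7-octahydronaphthalen-1-yl]ethyl}-9-borabicyclo[3.3.1]nonane | C(C[C@@]1(C)C2=CCCC(C)(C)[C@@H]2CC[C@H]1C)B3C4CCCC3CCC4
F7 | step 5 | (4aS,7R)-4,4,7,8-tetramethyl-3,4,4a,5,6,7-hexahydronaphthalen-1(2H)-one | C[C@@H]1CC[C@H]2C(C)(C)CCC(=O)C2=C1C
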